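In a one-step world with a single side path beside it, the share of target in target plus side product A is a plain ratio: call S the target rate over the side-product rate, both as fractions of the charge per hour, and the share is S over one plus S.

| flask | starting material | partner | remark | time |
|---|---|---|---|---|
| Sunday's | 21 mM | 4 equiv | run made earlier |  |
| Saturday's | 21 mM | 2.7 equiv | run made earlier |  |
| Friday's | 21 mM | 6 equiv | run made earlier |  |
| Monday's | 10 mM | 4 equiv | run made earlier |  |
| eta | 21 mM | 4.00 equiv (fed, over 5.0 h) | all else is in the flask from the start; the feed brings no volume worth counting | 6.0 h |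
| alpha | 21 mM (fed, over 5.0 h) | 4.00 equiv | all else is in the flask from the start; the feed brings no volume worth counting | 6.0 h |
| beta | 21 mM | 4.00 equiv | everything together at the start | 6.0 h |
| delta | 21 mM (in portions, 2, over 5.0 h) | 4.00 equiv | first portion at the start, last at 5.0 h | 6.0 h |

| run | time / h | target / % | side product A / % |
|---|---|---|---|
| Sunday's | 0.250 | 3.7 | 0 |
| Sunday's | 0.500 | 3.2 | 0 |
| Sunday's | 1.00 | 2.6 | 0 |
| Sunday's | 2.00 | 6.2 | 1.9 |
| Sunday's | 4.00 | 8.9 | 0 |
| Saturday's | 0.667 | 3.8 | 1.7 |
| Saturday's | 1.33 | 5.1 | 0.8 |
| Saturday's | 2.00 | 5.5 | 3.7 |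
| Saturday's | 3.00 | 4.7 | 3.7 |
| Saturday's | 4.00 | 7.4 | 0.6 |
| Friday's | 0.333 | 2.6 | 1.3 |
| Friday's | 0.833 | 5.8 | 0 |
| Friday's | 1.50 | 6.1 | 2.1 |
| Friday's | 2.50 | 10.2 | 4.2 |
| Friday's | 4.00 | 12.4 | 0.8 |
| Monday's | 0.250 | 0 | 0 |
| Monday's | 0.500 | 1.1 | 0 |
| Monday's | 1.00 | 2.7 | 0.8 |
| Monday's | 2.00 | 3.1 | 0.7 |
| Monday's | 4.00 | 6.3 | 1.6 |

(standard deviation of a reading: 1 percentage point)

- a reading or a percentage of target counts all its forms, free or not

- the flask with the highest share of target in target plus side product A ("all alike" if they lie within 1.5 percentage points) (eta / alpha / beta / delta / all alike)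
- share of target in target plus side product A at the end, eta
- share of target in target plus side product A at the end, alpha
- share of target in target plus side product A at the end, beta
- share of target in target plus side product A at the end, delta

I need two rates. For side product A, I draw a line through the origin and the A readings of the four runs, which gives 0.00532 h⁻¹. For target, I take Sunday's run, which has beta's recipe: between 2.00 h and 4.00 h it climbs from 6.2% to 8.9%, so 0.0135 h⁻¹, slower than the 0.0310 h⁻¹ of the first stretch. Their ratio is 2.54: this is the late selectivity factor, target made per side product A in a flask of Sunday's recipe past 2.00 h. With 1 percentage point on each reading, it is a rough figure.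

Alpha's starting material arrives on average at 2.50 h, inside that late stretch. If the slowing belongs to the partner's age and not to starting material used up, I expect alpha near 71.7%.

The forecast says eta 75%, alpha 84%, beta 82%, delta 85%, and picks delta: “Keeping starting material low (alpha, delta) changes nothing if A is first order, but helps if A is second order.” My alpha stands lower.

Alpha gives 72.8%, while beta ranks first at 81.4%, with delta at 79.0% and eta at 76.8%. At the end of its feed, alpha holds 75.9% of the starting material charged beside 14.0% of the partner's own charge. Turned back, alpha's share means a ratio of 2.67, against the 2.54 read from Sunday's run.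

    starting material + target ⇌ idle adduct, settled at all times (K = 22.0 M⁻¹)
    starting material → side product A (k = 1.00 × 10⁻⁴ min⁻¹)
    2 partner → homo dimer (k = 0.0600 M⁻¹ min⁻¹)
    2 starting material → side product B (k = 0.0620 M⁻¹ min⁻¹)
    starting material + partner → target (k = 0.0140 M⁻¹ min⁻¹)
    partner → decomposed reagent (k = 0.00270 min⁻¹)

For alpha at 84 mM, equivalents held, I multiply the factor by the charge ratio, taking the partner concentration in the target step to scale with the charge: 10.1, a share of 91.0%. The computed flask gives 81.6%, which is lower.

The runs were generated by integration from invented constants; the scatter is artificial.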